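**Plan**

- Retrosynthesis: the two hydroxyls are unmasked last (aryl pivalate on ring A, silyl ether on the ring B CH2OH). Ring A is then cut at C1–C2 and C3–C4 (C1 = ester carbon, C2 = aryloxy, C3 = H, C4 = methyl, C5 = prenyl, C6 = OH), with CO2 restored as a lactone bridge.
- Enabling feature: ring A is a hexasubstituted methyl salicylate. Its C1(CO2Me)–C6(O)–C5(prenyl)–C4(CH3) array is the C3–C4–C5–C6 array of a 3-methoxycarbonyl-2-pyranone, and C2(OAr)–C3(H) is an aryloxyacetylene, so the diaryl ether oxygen arrives on the alkyne.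
- Forward, pyranone arm: a dioxinone is iodinated and prenylated, opened thermally to an acylketene that is annulated with malonate, and the 4-hydroxyl is pivaloylated.
- Forward, alkyne arm: 2,4-dimethoxyphenol is ortho-formylated, reduced, silylated, converted into its dichlorovinyl ether and eliminated to the ynol ether. Ring B is present from the start; ring A forms in the cycloaddition, and two deprotections finish.
- Stereochemistry: the target has no stereocenter and no stereogenic double bond. The only selectivity to control is the regiochemistry of the cycloaddition.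

Key step: step 10

Remark: ring A keeps the numbering given above throughout, prenyl means 3-methylbut-2-en-1-yl, and all five starting materials are taken as commercial.

**Route**

Step 1
Reactants: 1 2,2,6-trimethyl-4H-1,3-dioxin-4-one
Product: 2 5-iodo-2,2,6-trimethyl-4H-1,3-dioxin-4-one
Conditions: N-iodosuccinimide, AcOH, rt, dark
Reagents that add atoms: N-iodosuccinimide, O=C1CCC(=O)N1I
Why: C5 is the nucleophilic α-carbon of a vinylogous carbonate, so electrophilic iodination of this enol ether carbon gives the vinyl iodide cleanly.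

Step 2
Reactants: 2 5-iodo-2,2,6-trimethyl-4H-1,3-dioxin-4-one; 3 tributyl(3-methylbut-2-en-1-yl)stannane
Product: 4 2,2,6-trimethyl-5-(3-methylbut-2-en-1-yl)-4H-1,3-dioxin-4-one
Conditions: Pd(PPh3)4 (5 mol %), CuI (10 mol %), DMF, 50 °C
Reagents that add atoms: none
Why: Stille cross-coupling: zerovalent palladium inserts into the activated vinyl C–I bond below the temperature at which the dioxinone cycloreverts, and reductive elimination at the less hindered allyl terminus should deliver the linear prenyl group.

Step 3
Reactants: 4 2,2,6-trimethyl-5-(3-methylbut-2-en-1-yl)-4H-1,3-dioxin-4-one; 5 dimethyl malonate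
Product: 8 methyl 4-hydroxy-6-methyl-5-(3-methylbut-2-en-1-yl)-2-oxo-2H-pyran-3-carboxylate, via acetyl prenyl ketene 6 (not isolated), via acylmalonate adduct 7 (not isolated)
Conditions: NaH (1.1 equiv), 5 (1.2 equiv), toluene, 110 °C; then 1 M HCl
Reagents that add atoms: none
Why: Thermal retro-(4+2) cleavage of the dioxinone releases acetone and the acylketene, which C-acylates sodium dimethyl malonate; the enolised acetyl oxygen then lactonises onto a malonate ester (acylketene trapping and lactonisation, the dioxinone counterpart of the diketene–malonate pyranone synthesis).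

Step 4
Reactants: 8 methyl 4-hydroxy-6-methyl-5-(3-methylbut-2-en-1-yl)-2-oxo-2H-pyran-3-carboxylate
Product: 9 methyl 6-methyl-5-(3-methylbut-2-en-1-yl)-2-oxo-4-(pivaloyloxy)-2H-pyran-3-carboxylate
Conditions: PivCl, Et3N, CH2Cl2, 0 °C
Reagents that add atoms: pivaloyl chloride, CC(C)(C)C(Cl)=O
Why: O-acylation of the acidic 4-hydroxyl (a vinylogous carboxylic acid) with an acid chloride and amine base; C-acylation is excluded because C3 is fully substituted, and the hindered pivalate resists later acyl transfer.

Step 5
Reactants: 10 2,4-dimethoxyphenol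
Product: 11 2-hydroxy-3,5-dimethoxybenzaldehyde
Conditions: (CH2O)n, MgCl2, Et3N, MeCN, reflux; then 1 M HCl
Reagents that add atoms: paraformaldehyde (reacting as formaldehyde), C=O
Why: Casnati–Skattebøl ortho-formylation: the magnesium phenoxide delivers formaldehyde to the only free ortho position, and the benzylic alkoxide is oxidised by hydride transfer to a second formaldehyde.

Step 6
Reactants: 11 2-hydroxy-3,5-dimethoxybenzaldehyde
Product: 12 2-(hydroxymethyl)-4,6-dimethoxyphenol
Conditions: NaBH4, MeOH, 0 °C
Reagents that add atoms: none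
Why: Borohydride reduction of the aryl aldehyde to the benzylic alcohol under mild, non-acidic conditions that leave the electron-rich salicyl alcohol intact.

Step 7
Reactants: 12 2-(hydroxymethyl)-4,6-dimethoxyphenol
Product: 13 2,4-dimethoxy-6-[(triisopropylsilyloxy)methyl]phenol
Conditions: TIPSCl (1.05 equiv), imidazole, CH2Cl2, 0 °C
Reagents that add atoms: chlorotriisopropylsilane, CC(C)[Si](Cl)(C(C)C)C(C)C
Why: Silyl ether formation: the unhindered primary benzylic hydroxyl should react with the bulky chlorosilane much faster than the phenol, which is flanked by two ortho substituents.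

Step 8
Reactants: 13 2,4-dimethoxy-6-[(triisopropylsilyloxy)methyl]phenol; 14 trichloroethylene
Product: 16 2-[(E)-1,2-dichloroethenyloxy]-1,5-dimethoxy-3-[(triisopropylsilyloxy)methyl]benzene, via dichloroacetylene 15 (not isolated)
Conditions: K2CO3, DMF, 70 °C
Reagents that add atoms: none
Why: First stage of the Greene ynol ether synthesis: carbonate dehydrochlorinates trichloroethylene to dichloroacetylene, and the phenoxide adds to it in anti fashion to give the (E)-dichlorovinyl ether.

Step 9
Reactants: 16 2-[(E)-1,2-dichloroethenyloxy]-1,5-dimethoxy-3-[(triisopropylsilyloxy)methyl]benzene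
Product: 19 2-(ethynyloxy)-1,5-dimethoxy-3-[(triisopropylsilyloxy)methyl]benzene, via chloroethynyl ether 17 (not isolated), via lithium aryloxyacetylide 18 (not isolated)
Conditions: n-BuLi (2.5 equiv), Et2O, −78 to −40 °C; then MeOH, −78 °C
Reagents that add atoms: none
Why: Second stage of the Greene ynol ether synthesis: deprotonation and elimination of LiCl give the chloroalkynyl ether, lithium–chlorine exchange gives the acetylide, and methanol protonates it to the terminal aryloxyacetylene, which is used at once.

Step 10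
Reactants: 9 methyl 6-methyl-5-(3-methylbut-2-en-1-yl)-2-oxo-4-(pivaloyloxy)-2H-pyran-3-carboxylate; 19 2-(ethynyloxy)-1,5-dimethoxy-3-[(triisopropylsilyloxy)methyl]benzene
Product: 21 methyl 2-{2,4-dimethoxy-6-[(triisopropylsilyloxy)methyl]phenoxy}-4-methyl-5-(3-methylbut-2-en-1-yl)-6-(pivaloyloxy)benzoate, via bridged lactone cycloadduct 20 (not isolated)
Conditions: toluene, 120 °C, sealed tube; 19 added slowly to 9 (2 equiv)
Reagents that add atoms: none
Why: The pyranone is an electron-poor diene (LUMO lowered by the C3 ester and the lactone carbonyl) and the aryloxyacetylene an electron-rich 2π partner, so they should combine in a thermal inverse-electron-demand (4+2) cycloaddition that is concerted but asynchronous, the nucleophilic CH terminus of the ynol ether bonding ahead to pyranone C6 while the oxygen-bearing carbon closes onto C3. The closest known reaction type is the Diels–Alder/retro-Diels–Alder benzannulation of 3-alkoxycarbonyl-2-pyranones with ketene acetals, ynamines and alkynyl ethers, which gives salicylate-type arenes. Ring A is closed by this intermolecular (4+2) addition through the bridged 2-oxabicyclo[2.2.2]octadienone 20, from which retro-(4+2) loss of CO2 is fast at the reaction temperature and makes the benzannulation irreversible. No stereocenter is created in the product, since both bridgehead carbons of racemic 20 become arene carbons. The selectivity needed is regiochemical, with the aryloxy carbon next to the ester carbon, and it is secured by the matched polarisation of the partners (β-carbon of the ynol ether nucleophilic, C6 of the dienyl ester electrophilic). The pivalate masks the acidic 4-hydroxyl, which would otherwise add to the ynol ether, and slow addition of 19 to excess hot 9 limits thermal oligomerisation of the alkyne.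

Step 11
Reactants: 21 methyl 2-{2,4-dimethoxy-6-[(triisopropylsilyloxy)methyl]phenoxy}-4-methyl-5-(3-methylbut-2-en-1-yl)-6-(pivaloyloxy)benzoate
Product: 22 methyl 2-{2,4-dimethoxy-6-[(triisopropylsilyloxy)methyl]phenoxy}-6-hydroxy-4-methyl-5-(3-methylbut-2-en-1-yl)benzoate
Conditions: K2CO3 (0.2 equiv), MeOH, 40 °C
Reagents that add atoms: none
Why: Base-catalysed methanolysis (transesterification) of the aryl pivalate; exchange at the methyl ester is degenerate, and the silyl ether and prenyl group are inert to methoxide.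

Step 12
Reactants: 22 methyl 2-{2,4-dimethoxy-6-[(triisopropylsilyloxy)methyl]phenoxy}-6-hydroxy-4-methyl-5-(3-methylbut-2-en-1-yl)benzoate
Product: 23 methyl 2-hydroxy-6-[2-(hydroxymethyl)-4,6-dimethoxyphenoxy]-4-methyl-3-(3-methylbut-2-en-1-yl)benzoate (CNP0583011.0)
Conditions: Bu4NF (1.2 equiv), THF, 0 °C to rt
Reagents that add atoms: none
Why: Fluoride-induced desilylation of the benzylic silyl ether under basic conditions, which avoids the acid that would cyclise the ortho-prenyl phenol to a chroman.

**Compound list**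

1 | 2,2,6-trimethyl-4H-1,3-dioxin-4-one | CC1=CC(=O)OC(C)(C)O1 | starting material
2 | 5-iodo-2,2,6-trimethyl-4H-1,3-dioxin-4-one | CC1=C(I)C(=O)OC(C)(C)O1 | intermediate
3 | tributyl(3-methylbut-2-en-1-yl)stannane | CCCC[Sn](CCCC)(CCCC)CC=C(C)C | starting material
4 | 2,2,6-trimethyl-5-(3-methylbut-2-en-1-yl)-4H-1,3-dioxin-4-one | CC1=C(CC=C(C)C)C(=O)OC(C)(C)O1 | intermediate
5 | dimethyl malonate | COC(=O)CC(=O)OC | starting material
6 | 2-acetyl-5-methylhexa-1,4-dien-1-one (acetyl prenyl ketene) | CC(=O)C(CC=C(C)C)=C=O | intermediate (not isolated)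
7 | dimethyl 2-(2-acetyl-5-methylhex-4-enoyl)malonate, present in the flask as its sodium enolate | COC(=O)C(C(=O)OC)C(=O)C(CC=C(C)C)C(C)=O | intermediate (not isolated)
8 | methyl 4-hydroxy-6-methyl-5-(3-methylbut-2-en-1-yl)-2-oxo-2H-pyran-3-carboxylate | COC(=O)C1=C(O)C(CC=C(C)C)=C(C)OC1=O | intermediate
9 | methyl 6-methyl-5-(3-methylbut-2-en-1-yl)-2-oxo-4-(pivaloyloxy)-2H-pyran-3-carboxylate | COC(=O)C1=C(OC(=O)C(C)(C)C)C(CC=C(C)C)=C(C)OC1=O | intermediate
10 | 2,4-dimethoxyphenol | COc1ccc(O)c(OC)c1 | starting material
11 | 2-hydroxy-3,5-dimethoxybenzaldehyde | COc1cc(C=O)c(O)c(OC)c1 | intermediate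
12 | 2-(hydroxymethyl)-4,6-dimethoxyphenol | COc1cc(CO)c(O)c(OC)c1 | intermediate
13 | 2,4-dimethoxy-6-[(triisopropylsilyloxy)methyl]phenol | COc1cc(CO[Si](C(C)C)(C(C)C)C(C)C)c(O)c(OC)c1 | intermediate
14 | trichloroethylene | ClC=C(Cl)Cl | starting material
15 | dichloroacetylene | ClC#CCl | intermediate (not isolated)
16 | 2-[(E)-1,2-dichloroethenyloxy]-1,5-dimethoxy-3-[(triisopropylsilyloxy)methyl]benzene | COc1cc(CO[Si](C(C)C)(C(C)C)C(C)C)c(O/C(Cl)=C\Cl)c(OC)c1 | intermediate
17 | 2-(chloroethynyloxy)-1,5-dimethoxy-3-[(triisopropylsilyloxy)methyl]benzene | COc1cc(CO[Si](C(C)C)(C(C)C)C(C)C)c(OC#CCl)c(OC)c1 | intermediate (not isolated)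
18 | lithium 2-{2,4-dimethoxy-6-[(triisopropylsilyloxy)methyl]phenoxy}ethynide | COc1cc(CO[Si](C(C)C)(C(C)C)C(C)C)c(OC#C[Li])c(OC)c1 | intermediate (not isolated)
19 | 2-(ethynyloxy)-1,5-dimethoxy-3-[(triisopropylsilyloxy)methyl]benzene | COc1cc(CO[Si](C(C)C)(C(C)C)C(C)C)c(OC#C)c(OC)c1 | intermediate
20 | methyl 5-{2,4-dimethoxy-6-[(triisopropylsilyloxy)methyl]phenoxy}-1-methyl-7-(3-methylbut-2-en-1-yl)-3-oxo-8-(pivaloyloxy)-2-oxabicyclo[2.2.2]octa-5,7-diene-4-carboxylate, racemic, bridgeheads fixed by the bicycle | COC(=O)C12C(=O)OC(C)(C=C1Oc3c(CO[Si](C(C)C)(C(C)C)C(C)C)cc(OC)cc3OC)C(CC=C(C)C)=C2OC(=O)C(C)(C)C | intermediate (not isolated)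
21 | methyl 2-{2,4-dimethoxy-6-[(triisopropylsilyloxy)methyl]phenoxy}-4-methyl-5-(3-methylbut-2-en-1-yl)-6-(pivaloyloxy)benzoate | COC(=O)c1c(Oc2c(CO[Si](C(C)C)(C(C)C)C(C)C)cc(OC)cc2OC)cc(C)c(CC=C(C)C)c1OC(=O)C(C)(C)C | intermediate
22 | methyl 2-{2,4-dimethoxy-6-[(triisopropylsilyloxy)methyl]phenoxy}-6-hydroxy-4-methyl-5-(3-methylbut-2-en-1-yl)benzoate | COC(=O)c1c(Oc2c(CO[Si](C(C)C)(C(C)C)C(C)C)cc(OC)cc2OC)cc(C)c(CC=C(C)C)c1O | intermediate
23 | methyl 2-hydroxy-6-[2-(hydroxymethyl)-4,6-dimethoxyphenoxy]-4-methyl-3-(3-methylbut-2-en-1-yl)benzoate | COC(=O)c1c(Oc2c(CO)cc(OC)cc2OC)cc(C)c(CC=C(C)C)c1O | target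

**Count and risks**

Total steps: 12. Longest linear sequence: 8 steps (steps 5 to 12, from 2,4-dimethoxyphenol); the pyranone arm (steps 1 to 4) joins at step 10.

The three steps most likely to fail:

Step 10. Thermal oligomerisation of the terminal ynol ether may outrun cycloaddition to the fully substituted, moderately activated diene, and acyl transfer from the pyranone pivalate may compete at 120 °C. The fallback makes the ether bond after the ring; it sets out from 9 and comes back to the route at 21. Pyranone 9 is heated in toluene with the robust ketene acetal 1,1-bis(trimethylsilyloxy)ethene (C=C(O[Si](C)(C)C)O[Si](C)(C)C), the classical partner class for this diene. After loss of CO2 and trimethylsilanol this should give methyl 4-methyl-5-(3-methylbut-2-en-1-yl)-6-(pivaloyloxy)-2-(trimethylsilyloxy)benzoate F1. Aqueous work-up hydrolyses it to methyl 2-hydroxy-4-methyl-5-(3-methylbut-2-en-1-yl)-6-(pivaloyloxy)benzoate F2. Tf2O and pyridine in CH2Cl2 convert this phenol into methyl 4-methyl-5-(3-methylbut-2-en-1-yl)-6-(pivaloyloxy)-2-(trifluoromethylsulfonyloxy)benzoate F3. Palladium-catalysed diaryl ether formation with phenol 13 (Pd(OAc)2, 2-(di-tert-butylphosphino)-2',4',6'-triisopropylbiphenyl, K3PO4, toluene, 100 °C) then gives 21.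

Step 3. The α-branched acylketene may dimerise or be O-acylated by the malonate enolate instead of C-acylated, and lactonisation of the hindered adduct may stall. The fallback builds the ring with the unbranched ketene and brings in the prenyl group afterwards; it sets out from 1 and 5 and comes back at 9. Dioxinone 1 and the sodium salt of 5 (toluene, 110 °C, acid work-up) give methyl 4-hydroxy-6-methyl-2-oxo-2H-pyran-3-carboxylate F4. N-Bromosuccinimide in DMF brominates the only ring C–H to give methyl 5-bromo-4-hydroxy-6-methyl-2-oxo-2H-pyran-3-carboxylate F5. Pivaloylation as in step 4 gives methyl 5-bromo-6-methyl-2-oxo-4-(pivaloyloxy)-2H-pyran-3-carboxylate F6. Stille coupling of this bromide with stannane 3 (Pd(PPh3)4, CuI, DMF, 60 °C) then gives 9.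

Step 2. Allyl transposition at palladium may give the 1,1-dimethylallyl isomer, and the dioxinone may cyclorevert at the coupling temperature. The fallback replaces cross-coupling by a low-temperature organomagnesium allylation; it sets out from 2 and comes back at 4. Iodine–magnesium exchange (i-PrMgCl·LiCl, THF, −30 °C) gives 5-(chloromagnesio)-2,2,6-trimethyl-4H-1,3-dioxin-4-one F7. This is alkylated at the primary carbon of 1-bromo-3-methylbut-2-ene (CC(C)=CCBr) with Li2CuCl4 (cat.) at −30 to 0 °C to give 4.

Further compounds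
F1 | step 10 | methyl 4-methyl-5-(3-methylbut-2-en-1-yl)-6-(pivaloyloxy)-2-(trimethylsilyloxy)benzoate | COC(=O)c1c(O[Si](C)(C)C)cc(C)c(CC=C(C)C)c1OC(=O)C(C)(C)C
F2 | step 10 | methyl 2-hydroxy-4-methyl-5-(3-methylbut-2-en-1-yl)-6-(pivaloyloxy)benzoate | COC(=O)c1c(O)cc(C)c(CC=C(C)C)c1OC(=O)C(C)(C)C
F3 | step 10 | methyl 4-methyl-5-(3-methylbut-2-en-1-yl)-6-(pivaloyloxy)-2-(trifluoromethylsulfonyloxy)benzoate | COC(=O)c1c(OS(=O)(=O)C(F)(F)F)cc(C)c(CC=C(C)C)c1OC(=O)C(C)(C)C
F4 | step 3 | methyl 4-hydroxy-6-methyl-2-oxo-2H-pyran-3-carboxylate | COC(=O)C1=C(O)C=C(C)OC1=O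
F5 | step 3 | methyl 5-bromo-4-hydroxy-6-methyl-2-oxo-2H-pyran-3-carboxylate | COC(=O)C1=C(O)C(Br)=C(C)OC1=O
F6 | step 3 | methyl 5-bromo-6-methyl-2-oxo-4-(pivaloyloxy)-2H-pyran-3-carboxylate | COC(=O)C1=C(OC(=O)C(C)(C)C)C(Br)=C(C)OC1=O
F7 | step 2 | 5-(chloromagnesio)-2,2,6-trimethyl-4H-1,3-dioxin-4-one | CC1=C([Mg]Cl)C(=O)OC(C)(C)O1
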